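**Retrosynthetic overview**
1. The strategy rests on ring A: C5, C6, C7 and C8 all carry oxygen, O5 and O8 are para, and the ring is fused to pyranone ring C along C4a–C8a. These four carbons and their oxygens map onto the four carbons of dimethyl squarate, and C8a/C4a onto the O-bearing carbon and its CH neighbour of a γ-pyrone.
2. The O3 benzyl ether is removed last. Before that, ring A is disconnected at C4a–C5 to a 4-methoxy-4-(4-oxopyran-2-yl)cyclobutenone (4π opening, 6π closure). The carbinol oxygen is methylated before the expansion, so O8 arrives as OMe and O5 as the free, chelated phenol.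
3. The cyclobutenone comes from addition of the C6-lithiated 3-(benzyloxy)-2-(4-methoxyphenyl)-4-pyranone to dimethyl squarate. The pyranone comes from pyromeconic acid by C2 bromination, O-benzylation and Suzuki–Miyaura coupling.
4. Order of rings: ring C is bought, ring B is attached by cross-coupling, ring A is formed last in the key step.

Key step: step 6

Remark: pyromeconic acid (3-hydroxy-4H-pyran-4-one), the decarboxylation product of comenic acid, is assumed to be purchasable; this removes a high-temperature decarboxylation followed by re-metalation at the same carbon.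

**Step 1**
Reactants: 1 3-hydroxy-4H-pyran-4-one (pyromeconic acid)
Product: 2 2-bromo-3-hydroxy-4H-pyran-4-one
Conditions: NBS (1.0 equiv), MeCN, 0 °C → rt
Reagents that add atoms: N-bromosuccinimide, O=C1CCC(=O)N1Br
Why: Electrophilic bromination of the enol of a 3-hydroxy-4-pyranone should occur at C2, the enol β-carbon next to the ring oxygen, as at the corresponding carbon of kojic and comenic acids.

**Step 2**
Reactants: 2 2-bromo-3-hydroxy-4H-pyran-4-one
Product: 3 3-(benzyloxy)-2-bromo-4H-pyran-4-one
Conditions: BnBr, K2CO3, DMF, rt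
Reagents that add atoms: benzyl bromide, BrCc1ccccc1
Why: Williamson etherification of the acidic enolic hydroxyl with a carbonate base, which is too weak a nucleophile to displace the vinylogous acyl bromide.

**Step 3**
Reactants: 3 3-(benzyloxy)-2-bromo-4H-pyran-4-one; 4 4-methoxyphenylboronic acid
Product: 5 3-(benzyloxy)-2-(4-methoxyphenyl)-4H-pyran-4-one
Conditions: Pd(PPh3)4 (5 mol %), K2CO3, 1,4-dioxane/H2O, 85 °C
Reagents that add atoms: none
Why: Suzuki–Miyaura coupling, in which the C2–Br bond of a vinylogous acyl bromide should add readily to zerovalent palladium and the mild carbonate base should spare the base-sensitive pyranone.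

**Step 4**
Reactants: 5 3-(benzyloxy)-2-(4-methoxyphenyl)-4H-pyran-4-one; 6 dimethyl squarate
Product: 9 4-[5-(benzyloxy)-6-(4-methoxyphenyl)-4-oxo-4H-pyran-2-yl]-4-hydroxy-2,3-dimethoxycyclobut-2-en-1-one (racemic), via pyranyllithium 7 (not isolated), via lithium alkoxide 8 (not isolated)
Conditions: LiTMP (from TMPH and n-BuLi), THF, −78 °C; then 6, −78 °C; NH4Cl (aq), −78 °C
Reagents that add atoms: none
Why: Deprotonative lithiation followed by 1,2-addition of an organolithium to a squarate carbonyl: the hindered, non-nucleophilic lithium amide should remove the C6 hydrogen next to the ring oxygen (C2 being blocked by the aryl group), as strong lithium bases do in 1-alkyl-4-pyridones, 4-quinolones and chromones, and the vinyllithium should add once to dimethyl squarate at −78 °C to give the racemic carbinol, whose configuration is of no consequence.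

**Step 5**
Reactants: 9 4-[5-(benzyloxy)-6-(4-methoxyphenyl)-4-oxo-4H-pyran-2-yl]-4-hydroxy-2,3-dimethoxycyclobut-2-en-1-one (racemic)
Product: 10 4-[5-(benzyloxy)-6-(4-methoxyphenyl)-4-oxo-4H-pyran-2-yl]-2,3,4-trimethoxycyclobut-2-en-1-one (racemic)
Conditions: MeI, Ag2O, 4 Å MS, MeCN, rt, dark
Reagents that add atoms: iodomethane, CI
Why: Purdie methylation, a near-neutral etherification established for tertiary 4-hydroxycyclobutenones, should fix the carbinol oxygen (the future O8) as its methyl ether without exposing the base-labile α-ketol to alkoxide conditions.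

**Step 6**
Reactants: 10 4-[5-(benzyloxy)-6-(4-methoxyphenyl)-4-oxo-4H-pyran-2-yl]-2,3,4-trimethoxycyclobut-2-en-1-one (racemic)
Product: 13 3-(benzyloxy)-5-hydroxy-6,7,8-trimethoxy-2-(4-methoxyphenyl)-4H-chromen-4-one, via dienylketene 11 (not isolated), via 4aH-dienone 12 (not isolated)
Conditions: p-xylene (degassed, 0.02 M), 138 °C, Ar
Reagents that add atoms: none
Why: Heating should open the cyclobutenone by 4π conrotation with the C4 methoxy group turning outward, as donor groups on the sp3 carbon do, which gives the (Z)-dienylketene 11 with the pyranyl group turned inward next to the ketene. A 6π disrotatory electrocyclisation then joins the electrophilic ketene carbon to the nucleophilic pyranone carbon C3 (the enol-ether β-carbon that becomes C4a), closing the six-membered carbocycle ring A as the 4aH-dienone 12, and enolisation of its doubly activated 4a-hydrogen gives the aromatic phenol 13 with the new 5-hydroxyl hydrogen-bonded to the C4 carbonyl. The closest known reaction is the Moore rearrangement of squarate-derived 4-aryl, 4-heteroaryl and 4-alkenyl cyclobutenones carrying a 4-hydroxy, 4-alkoxy or 4-silyloxy group, which gives hydroquinones or their mono-ethers; a 4-oxopyran-2-yl arm has not been tried, but its C2=C3 bond has little aromatic character and should behave like the alkenyl cases. No stereocentre is created: the carbinol centre of 10 is destroyed on ring opening and the 4a centre of 12 on enolisation. Two selectivities are needed: outward rotation of the methoxy group, which the donor substituent itself secures, and closure at a single carbon, which is secured because the pyranone carbon bonded to the cyclobutenone has only one carbon neighbour, the other being the ring oxygen. Because the carbinol oxygen was methylated in step 5, O8 emerges as the methyl ether and O5 as the free phenol, so a quinone-prone 5,8-hydroquinone never has to be handled or differentiated.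

**Step 7**
Reactants: 13 3-(benzyloxy)-5-hydroxy-6,7,8-trimethoxy-2-(4-methoxyphenyl)-4H-chromen-4-one
Product: 14 3,5-dihydroxy-6,7,8-trimethoxy-2-(4-methoxyphenyl)-4H-chromen-4-one
Conditions: H2 (1 atm), Pd/C (10 wt %), EtOAc/MeOH, rt
Reagents that add atoms: none
Why: Hydrogenolysis of the benzyl ether over palladium on carbon, the standard release of flavonols, should leave the tetrasubstituted C2=C3 bond, the methyl ethers and the chelated 5-hydroxyl untouched.

**Compound list**
1 | 3-hydroxy-4H-pyran-4-one (pyromeconic acid) | O=c1ccocc1O | starting material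
2 | 2-bromo-3-hydroxy-4H-pyran-4-one | O=c1ccoc(Br)c1O | intermediate
3 | 3-(benzyloxy)-2-bromo-4H-pyran-4-one | O=c1ccoc(Br)c1OCc1ccccc1 | intermediate
4 | 4-methoxyphenylboronic acid | COc1ccc(B(O)O)cc1 | starting material
5 | 3-(benzyloxy)-2-(4-methoxyphenyl)-4H-pyran-4-one | O=c1ccoc(-c2ccc(OC)cc2)c1OCc1ccccc1 | intermediate
6 | dimethyl squarate (3,4-dimethoxycyclobut-3-ene-1,2-dione) | COC1=C(OC)C(=O)C1=O | starting material
7 | [5-(benzyloxy)-6-(4-methoxyphenyl)-4-oxo-4H-pyran-2-yl]lithium | [Li]c1cc(=O)c(OCc2ccccc2)c(-c2ccc(OC)cc2)o1 | intermediate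
8 | lithium 1-[5-(benzyloxy)-6-(4-methoxyphenyl)-4-oxo-4H-pyran-2-yl]-2,3-dimethoxy-4-oxocyclobut-2-en-1-olate (racemic) | [Li+].[O-]C1(c2cc(=O)c(OCc3ccccc3)c(-c3ccc(OC)cc3)o2)C(OC)=C(OC)C1=O | intermediate
9 | 4-[5-(benzyloxy)-6-(4-methoxyphenyl)-4-oxo-4H-pyran-2-yl]-4-hydroxy-2,3-dimethoxycyclobut-2-en-1-one (racemic) | COC1=C(OC)C(O)(c2cc(=O)c(OCc3ccccc3)c(-c3ccc(OC)cc3)o2)C1=O | intermediate
10 | 4-[5-(benzyloxy)-6-(4-methoxyphenyl)-4-oxo-4H-pyran-2-yl]-2,3,4-trimethoxycyclobut-2-en-1-one (racemic) | COC1=C(OC)C(OC)(c2cc(=O)c(OCc3ccccc3)c(-c3ccc(OC)cc3)o2)C1=O | intermediate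
11 | (3Z)-4-[5-(benzyloxy)-6-(4-methoxyphenyl)-4-oxo-4H-pyran-2-yl]-2,3,4-trimethoxybuta-1,3-dien-1-one | O=C=C(OC)/C(OC)=C(\c1cc(=O)c(OCc2ccccc2)c(-c2ccc(OC)cc2)o1)OC | intermediate
12 | 3-(benzyloxy)-6,7,8-trimethoxy-2-(4-methoxyphenyl)-4aH-chromene-4,5-dione (racemic) | O=C1C(OC)=C(OC)C(OC)=C2OC(-c3ccc(OC)cc3)=C(OCc3ccccc3)C(=O)C12 | intermediate
13 | 3-(benzyloxy)-5-hydroxy-6,7,8-trimethoxy-2-(4-methoxyphenyl)-4H-chromen-4-one | COc1ccc(-c2oc3c(OC)c(OC)c(OC)c(O)c3c(=O)c2OCc2ccccc2)cc1 | intermediate
14 | 3,5-dihydroxy-6,7,8-trimethoxy-2-(4-methoxyphenyl)-4H-chromen-4-one (3,5-dihydroxy-6,7,8,4'-tetramethoxyflavone) | COc1ccc(-c2oc3c(OC)c(OC)c(OC)c(O)c3c(=O)c2O)cc1 | target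

**Step count and risks**
Total steps: 7. Longest linear sequence: 7 steps (1 → 2 → 3 → 5 → 9 → 10 → 13 → 14).

Steps most likely to fail:

1. Step 6. Closure of the dienylketene onto C3 of the electron-poor pyranone may be slower than on the aryl and alkenyl arms known so far, so that the ketene is lost by dimerisation, by capture by adventitious nucleophiles or by decomposition at the temperature needed. The fallback reverses the order of ring formation: ring A is made from the same squarate on a simple enol-ether arm, a known alkenyl case of the same rearrangement, and ring C is then closed by flavone chemistry. It sets out from dimethyl squarate 6. Addition of 1-methoxyvinyllithium (methyl vinyl ether, t-BuLi, THF, −78 °C) gives 4-hydroxy-2,3-dimethoxy-4-(1-methoxyethenyl)cyclobut-2-en-1-one F1, which is methylated (MeI, Ag2O) to 2,3,4-trimethoxy-4-(1-methoxyethenyl)cyclobut-2-en-1-one F2. Thermolysis in toluene should give 2,3,4,5-tetramethoxyphenol F3, whose single free ring position is C-acetylated (AcOH, BF3·OEt2, 90 °C, Friedel–Crafts type) to 1-(2-hydroxy-3,4,5,6-tetramethoxyphenyl)ethan-1-one F4. Claisen–Schmidt condensation with 4-methoxybenzaldehyde (KOH, EtOH) gives (E)-1-(2-hydroxy-3,4,5,6-tetramethoxyphenyl)-3-(4-methoxyphenyl)prop-2-en-1-one F5. Oxidative cyclisation (I2 cat., DMSO, 130 °C) gives 5,6,7,8-tetramethoxy-2-(4-methoxyphenyl)-4H-chromen-4-one F6. C3 hydroxylation with dimethyldioxirane followed by p-TsOH gives 3-hydroxy-5,6,7,8-tetramethoxy-2-(4-methoxyphenyl)-4H-chromen-4-one F7. Chelation-controlled cleavage of the 5-methyl ether (BCl3, CH2Cl2, −78 → 0 °C) comes back to the route at the target 14.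

2. Step 4. Deprotonation may take place at C5 next to the carbonyl instead of C6, after which β-elimination of the ring oxygen would fragment the pyranone; the lithiated pyranone may also add to unreacted 5 before the squarate is introduced. The fallback separates the C–H metalation from the carbonyl addition and sets out from 5. Zincation with the mild amide TMPZnCl·LiCl (THF, 25 °C), which should not fragment the ring, gives chloro[5-(benzyloxy)-6-(4-methoxyphenyl)-4-oxo-4H-pyran-2-yl]zinc F8. Iodolysis (I2) gives 3-(benzyloxy)-6-iodo-2-(4-methoxyphenyl)-4H-pyran-4-one F9, whose constitution can be checked before it is committed. Iodine–magnesium exchange (iPrMgCl·LiCl, THF, −78 °C) gives chloro[5-(benzyloxy)-6-(4-methoxyphenyl)-4-oxo-4H-pyran-2-yl]magnesium F10, which is added to 6 and, after an NH4Cl quench, comes back to the route at 9.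

3. Step 5. The hindered tertiary α-ketol may resist etherification or undergo ring cleavage or acyloin-type rearrangement on the basic silver oxide surface. The fallback differentiates O5 and O8 after the ring expansion by hydrogen bonding, not before it by position, and sets out from 9. Thermolysis of the free carbinol (degassed p-xylene, 138 °C, Ar) should give 3-(benzyloxy)-5,8-dihydroxy-6,7-dimethoxy-2-(4-methoxyphenyl)-4H-chromen-4-one F11. With air excluded, the unchelated 8-hydroxyl is methylated (Me2SO4 1.05 equiv, K2CO3, degassed acetone) while the 5-hydroxyl stays hydrogen-bonded to the C4 carbonyl, which comes back to the route at 13.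

**Further compounds**
F1 | step 6 | 4-hydroxy-2,3-dimethoxy-4-(1-methoxyethenyl)cyclobut-2-en-1-one (racemic) | COC(=C)C1(O)C(OC)=C(OC)C1=O
F2 | step 6 | 2,3,4-trimethoxy-4-(1-methoxyethenyl)cyclobut-2-en-1-one (racemic) | COC(=C)C1(OC)C(OC)=C(OC)C1=O
F3 | step 6 | 2,3,4,5-tetramethoxyphenol | COc1cc(O)c(OC)c(OC)c1OC
F4 | step 6 | 1-(2-hydroxy-3,4,5,6-tetramethoxyphenyl)ethan-1-one | CC(=O)c1c(O)c(OC)c(OC)c(OC)c1OC
F5 | step 6 | (E)-1-(2-hydroxy-3,4,5,6-tetramethoxyphenyl)-3-(4-methoxyphenyl)prop-2-en-1-one | COc1ccc(/C=C/C(=O)c2c(O)c(OC)c(OC)c(OC)c2OC)cc1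
F6 | step 6 | 5,6,7,8-tetramethoxy-2-(4-methoxyphenyl)-4H-chromen-4-one | COc1ccc(-c2cc(=O)c3c(OC)c(OC)c(OC)c(OC)c3o2)cc1
F7 | step 6 | 3-hydroxy-5,6,7,8-tetramethoxy-2-(4-methoxyphenyl)-4H-chromen-4-one | COc1ccc(-c2oc3c(OC)c(OC)c(OC)c(OC)c3c(=O)c2O)cc1
F8 | step 4 | chloro[5-(benzyloxy)-6-(4-methoxyphenyl)-4-oxo-4H-pyran-2-yl]zinc | Cl[Zn]c1cc(=O)c(OCc2ccccc2)c(-c2ccc(OC)cc2)o1
F9 | step 4 | 3-(benzyloxy)-6-iodo-2-(4-methoxyphenyl)-4H-pyran-4-one | COc1ccc(-c2oc(I)cc(=O)c2OCc2ccccc2)cc1
F10 | step 4 | chloro[5-(benzyloxy)-6-(4-methoxyphenyl)-4-oxo-4H-pyran-2-yl]magnesium | Cl[Mg]c1cc(=O)c(OCc2ccccc2)c(-c2ccc(OC)cc2)o1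
F11 | step 5 | 3-(benzyloxy)-5,8-dihydroxy-6,7-dimethoxy-2-(4-methoxyphenyl)-4H-chromen-4-one | COc1ccc(-c2oc3c(O)c(OC)c(OC)c(O)c3c(=O)c2OCc2ccccc2)cc1
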